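**Retrosynthetic overview**
1. Hypercalin B ⇒ cut the ring‑CH2–cyclopentane C–C bond (reductive Knoevenagel alkylation). This gives a dearomatised gem‑diprenyl benzoyl trione and a cyclopentane aldol aldehyde.
2. Aldol aldehyde ⇒ α,β‑epoxy aldehyde. Only the Cα–O bond is cleaved reductively, so the tertiary C–O bond stays.
3. Key disconnection is the tertiary C–O bond: epoxy aldehyde ⇒ cyclopentene carbaldehyde + hydroperoxide anion (nucleophilic epoxidation anti to isopropenyl). The plain aldol of the keto aldehyde is not used because it dehydrates to this enal.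
4. Enal ⇒ (S)‑limonene (ozonolysis/aldol ring contraction). Trione ⇒ 2,4,6‑trihydroxybenzophenone + 2 prenyl bromide (alkylative dearomatisation).
5. Ring order: cyclopentane (step 1), then a transient oxirane (step 2, opened in step 4). The six‑membered ring is bought as an arene and dearomatised in step 3.

Assumption: the target is handled as the enol tautomer written in the given SMILES, and 2,4,6‑trihydroxybenzophenone counts as a catalogue chemical.

**Step 1**
Reactants: 1 (S)-(−)-limonene
Product: 4 (5R)-2-methyl-5-(prop-1-en-2-yl)cyclopent-1-ene-1-carbaldehyde, via ring ozonide 2 (not isolated), via keto aldehyde 3 (not isolated)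
Conditions: O3 (1.0 equiv, Sudan Red 7B endpoint), CH2Cl2, −78 °C; Me2S, −78 °C to rt; then piperidine (0.3 equiv), AcOH (0.3 equiv), 40 °C
Reagents that add atoms: ozone, [O-][O+]=O
Why: Chemoselective ozonolysis takes the electron‑richer trisubstituted ring alkene before the 1,1‑disubstituted one, and the piperidine enamine of the aldehyde then closes on the methyl ketone (5‑enolexo intramolecular aldol condensation), the C5 stereocentre coming unchanged from limonene.

**Step 2**
Reactants: 4 (5R)-2-methyl-5-(prop-1-en-2-yl)cyclopent-1-ene-1-carbaldehyde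
Product: 5 (1R,2R,5S)-5-methyl-2-(prop-1-en-2-yl)-6-oxabicyclo[3.1.0]hexane-1-carbaldehyde
Conditions: 30% aq H2O2 (3 equiv), NaOH (0.2 equiv), MeOH, 0 °C
Reagents that add atoms: hydrogen peroxide, OO
Why: In this Weitz–Scheffer nucleophilic epoxidation, hydroperoxide anion adds reversibly to the β‑carbon (making the tertiary C–O bond of the target at C5) and the exocyclic enolate, whose neighbouring isopropenyl group sits pseudo‑axial to avoid allylic strain, closes on the O–O bond from the open face, so C1 and C5 both carry oxygen anti to isopropenyl while the unactivated isopropenyl alkene is inert to a nucleophilic oxidant.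

**Step 3**
Reactants: 6 2,4,6-trihydroxybenzophenone; 7 prenyl bromide
Product: 9 2-benzoyl-3,5-dihydroxy-6,6-bis(3-methylbut-2-en-1-yl)cyclohexa-2,4-dien-1-one, via monoprenyl ketone 8 (not isolated)
Conditions: 7 (2.1 equiv), KOH (3 equiv), H2O, 0 °C to rt; acidify, NaHCO3 extraction, chromatography
Reagents that add atoms: prenyl bromide (7), CC(C)=CCBr
Why: In this alkylative dearomatisation the phloroglucinolate is C‑prenylated to 8, whose substituted and most electron‑rich ring carbon takes the second prenyl group in competition with the free carbon, and 9, a much stronger acid than the aromatic 3,5‑isomer, is pulled out with NaHCO3; no stereocentre is formed.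

**Step 4**
Reactants: 5 (1R,2R,5S)-5-methyl-2-(prop-1-en-2-yl)-6-oxabicyclo[3.1.0]hexane-1-carbaldehyde; 9 2-benzoyl-3,5-dihydroxy-6,6-bis(3-methylbut-2-en-1-yl)cyclohexa-2,4-dien-1-one
Product: 12 hypercalin B, via aldol aldehyde 10 (not isolated), via alkylidene trione 11 (not isolated)
Conditions: 5, diethyl 2,6-dimethyl-1,4-dihydropyridine-3,5-dicarboxylate (Hantzsch ester, 2.4 equiv), Cp2TiCl2 (10 mol%), 2,4,5,6-tetra(carbazol-9-yl)isophthalonitrile (2 mol%), THF, 450 nm LED, rt; lamp off, then 9 (1.0 equiv), L-proline (20 mol%), EtOH, rt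
Reagents that add atoms: none
Why: Proposed new method: a titanocene/photoredox reductive opening of a fully substituted α,β‑epoxy aldehyde is relayed in the same flask into an organocatalytic reductive alkylation, with one charge of Hantzsch ester as the only reductant; the photoreduced cyanoarene turns Cp2TiCl2 into trivalent Cp2TiCl, which binds the oxirane oxygen and breaks the C1–O bond homolytically because only that cleavage gives a tertiary radical stabilised by the formyl group, so the tertiary C5–O bond of step 2 survives as a titanium alkoxide; polarity‑matched hydrogen‑atom transfer from the Hantzsch ester to the face away from the bulky Cp2Ti(Cl)O group, then protonolysis by the pyridinium formed, gives 10, and the low titanium loading suppresses titanium enolate formation and β‑elimination; with the lamp off, proline‑mediated Knoevenagel condensation of 10 with the C–H acid 9 gives 11, which takes hydride from the second equivalent of Hantzsch ester at the exocyclic carbon; the new cyclopentane stereocentre C1 is also under thermodynamic control, since it can epimerise through the proline enamine of 10 and the dienol of 11 and is most stable trans to both isopropenyl and methyl; the closest known reaction types are stoichiometric Cp2TiCl reduction of α,β‑epoxy ketones to β‑hydroxy ketones, titanocene/photoredox opening of simple epoxides with Hantzsch ester, and the proline/Hantzsch ester three‑component reductive alkylation of cyclic 1,3‑diones.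

**Compound list**
1 | (S)-(−)-limonene, (4S)-1-methyl-4-(prop-1-en-2-yl)cyclohex-1-ene | CC1=CC[C@H](CC1)C(C)=C | starting material
2 | (4S)-1-methyl-4-(prop-1-en-2-yl)-7,8,9-trioxabicyclo[4.2.1]nonane (ring ozonide, both bridge diastereomers) | CC12CC[C@@H](CC(OO1)O2)C(C)=C | intermediate
3 | (3S)-6-oxo-3-(prop-1-en-2-yl)heptanal | O=CC[C@H](CCC(C)=O)C(C)=C | intermediate
4 | (5R)-2-methyl-5-(prop-1-en-2-yl)cyclopent-1-ene-1-carbaldehyde | CC1=C(C=O)[C@@H](C(C)=C)CC1 | intermediate
5 | (1R,2R,5S)-5-methyl-2-(prop-1-en-2-yl)-6-oxabicyclo[3.1.0]hexane-1-carbaldehyde (oxirane anti to isopropenyl) | C=C(C)[C@H]1CC[C@]2(C)O[C@]12C=O | intermediate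
6 | 2,4,6-trihydroxybenzophenone | O=C(c1ccccc1)c1c(O)cc(O)cc1O | starting material
7 | prenyl bromide (1-bromo-3-methylbut-2-ene) | CC(C)=CCBr | starting material
8 | phenyl[2,4,6-trihydroxy-3-(3-methylbut-2-en-1-yl)phenyl]methanone | O=C(c1ccccc1)c1c(O)cc(O)c(CC=C(C)C)c1O | intermediate
9 | 2-benzoyl-3,5-dihydroxy-6,6-bis(3-methylbut-2-en-1-yl)cyclohexa-2,4-dien-1-one | OC1=CC(O)=C(C(=O)c2ccccc2)C(=O)C1(CC=C(C)C)CC=C(C)C | intermediate
10 | (1R,2S,5S)-2-hydroxy-2-methyl-5-(prop-1-en-2-yl)cyclopentane-1-carbaldehyde (CHO cis to OH, trans to isopropenyl) | C=C(C)[C@H]1CC[C@](C)(O)[C@@H]1C=O | intermediate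
11 | 2-benzoyl-3-hydroxy-6-{[(1R,2S,5S)-2-hydroxy-2-methyl-5-(prop-1-en-2-yl)cyclopentyl]methylidene}-4,4-bis(3-methylbut-2-en-1-yl)cyclohex-2-ene-1,5-dione (alkene geometry not defined) | C=C(C)[C@H]1CC[C@](C)(O)[C@@H]1C=C1C(=O)C(CC=C(C)C)(CC=C(C)C)C(O)=C(C(=O)c2ccccc2)C1=O | intermediate
12 | hypercalin B, 2-benzoyl-3,5-dihydroxy-4-{[(1R,2S,5S)-2-hydroxy-2-methyl-5-(prop-1-en-2-yl)cyclopentyl]methyl}-6,6-bis(3-methylbut-2-en-1-yl)cyclohexa-2,4-dien-1-one | C=C(C)[C@H]1CC[C@](C)(O)[C@@H]1CC1=C(O)C(CC=C(C)C)(CC=C(C)C)C(=O)C(C(=O)c2ccccc2)=C1O | target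

**Total step count:** 4. **Longest linear sequence:** 3 (1 → 4 → 5 → 12). Step 3 is the second branch.

**Three steps most likely to fail**

Step 4 (the proposed relay). The titanium Lewis acid could trigger a formyl shift in 5. Aldehyde 10 could also lose water back to 4, or undergo retro‑aldol cleavage to 3, before it condenses with 9.
The fallback uses known chemistry, sets out from 5 and comes back to the route at 10. It replaces the external reductant by an internal redox reaction.
- An N‑heterocyclic carbene made from 3-benzyl-5-(2-hydroxyethyl)-4-methylthiazolium chloride and iPr2NEt in CH2Cl2/MeOH opens the epoxy aldehyde through its acyl anion equivalent. This gives methyl (1R,2S,5S)-2-hydroxy-2-methyl-5-(prop-1-en-2-yl)cyclopentane-1-carboxylate F1.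
- iBu2AlH (2.2 equiv, CH2Cl2, −78 °C) reduces F1 to 10, which is isolated.
- Aldehyde 10 is then coupled with 9 in a separate proline/Hantzsch ester reductive alkylation, passing through 11 to 12.

Step 3 (gem‑diprenylation). The aromatic 3,5‑diprenyl isomer and the triprenyl product compete, so no more than about one third of the material is expected as 9.
The fallback sets out from 6 and comes back at 9. It blocks the third ring carbon before prenylation.
- Vilsmeier–Haack formylation (POCl3, DMF) gives 3-benzoyl-2,4,6-trihydroxybenzaldehyde F2.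
- With only one ring carbon free, 7 and KOH lead through 3-benzoyl-2,4,6-trihydroxy-5-(3-methylbut-2-en-1-yl)benzaldehyde F3 to 5-benzoyl-2,6-dihydroxy-3,3-bis(3-methylbut-2-en-1-yl)-4-oxocyclohexa-1,5-diene-1-carbaldehyde F4.
- Retro‑Claisen deformylation (K2CO3, MeOH), which attacks the most electrophilic of the three carbonyl groups on that carbon, then frees 9.

Step 2 (nucleophilic epoxidation). The β‑carbon of the tetrasubstituted enal is hindered. Hydroperoxide may attack the formyl group instead and cause Dakin‑type cleavage.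
The fallback sets out from 4 and comes back at 5. It still makes the same C–O bond, but with an electrophilic, hydroxyl‑directed oxidant.
- iBu2AlH reduces 4 to [(5R)-2-methyl-5-(prop-1-en-2-yl)cyclopent-1-en-1-yl]methanol F5.
- VO(acac)2/tBuOOH epoxidises only the allylic‑alcohol alkene, from the face anti to isopropenyl, giving [(1S,2R,5S)-5-methyl-2-(prop-1-en-2-yl)-6-oxabicyclo[3.1.0]hexan-1-yl]methanol F6.
- Dess–Martin oxidation of F6 gives 5.

**Further compounds**
F1 | step 4 | methyl (1R,2S,5S)-2-hydroxy-2-methyl-5-(prop-1-en-2-yl)cyclopentane-1-carboxylate | C=C(C)[C@H]1CC[C@](C)(O)[C@@H]1C(=O)OC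
F2 | step 3 | 3-benzoyl-2,4,6-trihydroxybenzaldehyde | O=Cc1c(O)cc(O)c(C(=O)c2ccccc2)c1O
F3 | step 3 | 3-benzoyl-2,4,6-trihydroxy-5-(3-methylbut-2-en-1-yl)benzaldehyde | O=Cc1c(O)c(CC=C(C)C)c(O)c(C(=O)c2ccccc2)c1O
F4 | step 3 | 5-benzoyl-2,6-dihydroxy-3,3-bis(3-methylbut-2-en-1-yl)-4-oxocyclohexa-1,5-diene-1-carbaldehyde | O=CC1=C(O)C(CC=C(C)C)(CC=C(C)C)C(=O)C(C(=O)c2ccccc2)=C1O
F5 | step 2 | [(5R)-2-methyl-5-(prop-1-en-2-yl)cyclopent-1-en-1-yl]methanol | CC1=C(CO)[C@@H](C(C)=C)CC1
F6 | step 2 | [(1S,2R,5S)-5-methyl-2-(prop-1-en-2-yl)-6-oxabicyclo[3.1.0]hexan-1-yl]methanol | C=C(C)[C@H]1CC[C@]2(C)O[C@]12CO
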